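A ratio was what I took from Saturday's run: target over electrophile times nucleophile left, with nucleophile counted one-to-one against target. I call it the levelling quotient, an apparent equilibrium constant.

all flasks: electrophile 14 mM
- Saturday's: nucleophile 24 mM; run made earlier
- green: nucleophile 28.0 mM; time 5.0 h
- amber: nucleophile 42.0 mM; time 5.0 h
- violet: nucleophile 63.0 mM; time 5.0 h

Saturday's run (percent of the electrophile charged)

| time / h | electrophile / % | target / % |
|---|---|---|
| 0.417 | 34 | 64 |
| 0.833 | 28 | 72 |
| 1.33 | 24 | 75 |
| 1.50 | 24 | 73 |
| 2.00 | 24 | 75 |
| 2.50 | 27 | 78 |

(each reading ± 1.5 percentage points)



- part of the electrophile that has reacted at the end, green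
- part of the electrophile that has reacted at the end, amber
- part of the electrophile that has reacted at the end, violet
- what raising the concentration of nucleophile from its lowest to its highest value here does to the part of the electrophile that has reacted (changes below 5 percentage points count as none) (it rises / no change / it falls)

From 1.33 h on, Saturday's electrophile averaged 24.8% and its target 75.2%. That left 13.5 mM of nucleophile, so the levelling quotient was 0.226 /mM.

I turned the question round. For the trend to read no change on this quotient, violet had to stand less than 5 percentage points above green. That just happens with green near 93.0%, at a quotient of 0.887 /mM, where violet stands at 97.8%; that quotient is 3.92 times mine. Such a quotient puts Saturday's electrophile at 9.09%, yet it levelled at 24.8%, with a scatter of 1.5 points per reading. One escape stayed open: a single run cannot show that the level depends on nucleophile at all.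

I kept the quotient. Because 1.33 h is short against 5.0 h, I took each flask as level at its end. Solving the quadratic for the amount reacted gave green 79.2%, amber 87.1% and violet 91.9%.

The forecast gave the same figures, 79%, 87% and 92%, with the answer it rises, and held that “equilibrium is reached well before 5 h in all three runs”.

The flasks gave green 87.8%, amber 98.8% and violet 99.8%: it rises, by 12 points.

    electrophile + nucleophile ⇌ acid set free + target (K = 0.170, k = 0.0709 /M/s)
    nucleophile + acid set free ⇌ protonated nucleophile, settled at all times (K = 47700 /M)
    nucleophile ⇌ dormant form (K = 0.250, k = 4.01 × 10⁻⁴ /s)
    acid set free + target → side product (k = 0.0348 /M/s)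

Amber at 5.00 h holds target 97.4% against electrophile 1.21%, where I had reckoned 87.1% reacted. Counted my way, that is a quotient of 2.84 /mM, or 12.6 times 0.226 /mM. The neighbour of amber charged with 10 mM of nucleophile, 0.714 equiv, parts the other way. There 0.226 /mM gives 45.3% reacted. That flask reached 35.6%, with 64.4% of its electrophile still unreacted.

(The data come from a simulation on assumed constants, and the scatter is random.)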